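Assumption: both enantiomers of 4-benzyloxazolidin-2-one and of the imidazolidinone organocatalyst count as commercially available; chain carbons are numbered C1 (pentyl end) to C19 (alkene end) as in the parent nonadecene.

**Retrosynthetic overview**
1. Target ⇒ C10 ester disconnection (stearoyl chloride) on the oxolane core, with the ring OH held as a PMB ether and the C10 OH released from a TBS ether.
2. The only ring, the oxolane, is closed once: 5-exo SN2 attack of the C9 hydroxyl on the C6 chloride (inversion) in a syn-1,3-chlorodiol.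
3. The chlorodiol comes from 1,3-syn reduction of a β-hydroxy ketone made by the key intermolecular lithium aldol (C7–C8 bond) between methyl ketone C8–C19 and (R)-2-chloroheptanal C1–C7.
4. Ketone: Evans enolate hydroxylation of the undec-10-enoyl imide, Weinreb amide, MeMgBr. Chloroaldehyde: organocatalytic α-chlorination of heptanal.

**Step 1**
Reactants: 1 (4R)-4-benzyl-1,3-oxazolidin-2-one; 2 undec-10-enoyl chloride
Product: 4 (4R)-4-benzyl-3-(undec-10-enoyl)-1,3-oxazolidin-2-one, via N-lithio oxazolidinone 3 (not isolated)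
Conditions: n-BuLi, THF, −78 °C; then 2, −78 → 0 °C
Reagents that add atoms: none
Why: N-acylation of the lithiated Evans auxiliary by the acid chloride is fast and clean and creates no new stereocenter.

**Step 2**
Reactants: 4 (4R)-4-benzyl-3-(undec-10-enoyl)-1,3-oxazolidin-2-one
Product: 6 (4R)-4-benzyl-3-[(2R)-2-hydroxyundec-10-enoyl]-1,3-oxazolidin-2-one, via sodium Z-enolate 5 (not isolated)
Conditions: NaN(SiMe3)2, THF, −78 °C; 2-(phenylsulfonyl)-3-phenyloxaziridine, −78 °C; AcOH in THF, −78 °C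
Reagents that add atoms: 2-(phenylsulfonyl)-3-phenyloxaziridine, O=S(=O)(c1ccccc1)N1OC1c1ccccc1
Why: Evans asymmetric enolate hydroxylation, in which the chelated Z-enolate is oxygenated by the Davis oxaziridine on the face opposite the C4 benzyl group, so the (4R)-auxiliary gives the (2R)-alcohol (future C10) while the isolated terminal alkene is untouched.

**Step 3**
Reactants: 6 (4R)-4-benzyl-3-[(2R)-2-hydroxyundec-10-enoyl]-1,3-oxazolidin-2-one
Product: 7 (2R)-2-hydroxy-N-methoxy-N-methylundec-10-enamide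
Conditions: MeNH(OMe)·HCl, AlMe3, CH2Cl2, 0 °C → rt; 1 M aq. HCl work-up
Reagents that add atoms: N,O-dimethylhydroxylamine hydrochloride, CNOC.Cl
Why: Weinreb transamination by the aluminum amide, assisted by the neighbouring aluminum alkoxide, cleaves the exocyclic imide C–N bond without epimerisation and returns the auxiliary.

**Step 4**
Reactants: 7 (2R)-2-hydroxy-N-methoxy-N-methylundec-10-enamide
Product: 8 (2R)-2-[(tert-butyldimethylsilyl)oxy]-N-methoxy-N-methylundec-10-enamide
Conditions: TBSCl, imidazole, DMF, rt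
Reagents that add atoms: tert-butyldimethylsilyl chloride, CC(C)(C)[Si](C)(C)Cl
Why: Standard silylation of a secondary alcohol; the bulky, non-chelating silyl ether later supports Felkin–Anh control at C9.

**Step 5**
Reactants: 8 (2R)-2-[(tert-butyldimethylsilyl)oxy]-N-methoxy-N-methylundec-10-enamide
Product: 10 (3R)-3-[(tert-butyldimethylsilyl)oxy]dodec-11-en-2-one, via bromomagnesium hemiaminal chelate 9 (not isolated)
Conditions: MeMgBr, THF, 0 °C; sat. aq. NH4Cl
Reagents that add atoms: methylmagnesium bromide, C[Mg]Br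
Why: Weinreb ketone synthesis, in which the stable five-membered magnesium chelate prevents over-addition and the α-silyloxy stereocenter is not enolised.

**Step 6**
Reactants: 11 heptanal
Product: 12 (2R)-2-chloroheptanal
Conditions: (5R)-5-benzyl-2,2,3-trimethylimidazolidin-4-one·CF3CO2H (5 mol %), 2,3,4,5,6,6-hexachlorocyclohexa-2,4-dien-1-one (1.2 equiv), acetone, −30 °C; cold pentane filtration, used at once
Reagents that add atoms: 2,3,4,5,6,6-hexachlorocyclohexa-2,4-dien-1-one, O=C1C(Cl)=C(Cl)C(Cl)=C(Cl)C1(Cl)Cl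
Why: Enamine organocatalysis (MacMillan α-chlorination), in which the E-enamine is chlorinated on the face away from the catalyst benzyl group; by that facial model the (5R)-catalyst should give the (R)-chloride (about 90% ee expected, and the sense should be confirmed by optical rotation of the derived chloro alcohol before use).

**Step 7**
Reactants: 10 (3R)-3-[(tert-butyldimethylsilyl)oxy]dodec-11-en-2-one; 12 (2R)-2-chloroheptanal
Product: 14 (6R,7S,10R)-10-[(tert-butyldimethylsilyl)oxy]-6-chloro-7-hydroxynonadec-18-en-9-one, via lithium enolate 13 (not isolated)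
Conditions: LiN(iPr)2, THF, −78 °C; then 12 (1.3 equiv), −78 °C; sat. aq. NH4Cl at −78 °C
Reagents that add atoms: none
Why: Intermolecular lithium aldol addition of the kinetic methyl enolate, which adds to the α-chloroaldehyde under Cornforth/Felkin–Anh control (anti to C–Cl) to give the 6,7-anti chlorohydrin with C7 as S; minor diastereomers, including those from the minor aldehyde enantiomer, are removed by chromatography.

**Step 8**
Reactants: 14 (6R,7S,10R)-10-[(tert-butyldimethylsilyl)oxy]-6-chloro-7-hydroxynonadec-18-en-9-one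
Product: 16 (6R,7S,9R,10R)-10-[(tert-butyldimethylsilyl)oxy]-6-chlorononadec-18-ene-7,9-diol, via diethylboron chelate 15 (not isolated)
Conditions: Et2BOMe, THF/MeOH (4:1), −78 °C; NaBH4, −78 °C; MeOH co-evaporation (no basic peroxide work-up)
Reagents that add atoms: none
Why: Narasaka–Prasad reduction, in which axial external hydride delivery to the six-membered boron chelate gives the 1,3-syn diol (C9 as R), reinforced by Felkin–Anh induction from the C10 silyloxy center (9,10-threo); the neutral work-up avoids epoxide formation from the chlorohydrin.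

**Step 9**
Reactants: 16 (6R,7S,9R,10R)-10-[(tert-butyldimethylsilyl)oxy]-6-chlorononadec-18-ene-7,9-diol
Product: 17 (2S,3S,5R)-5-[(1R)-1-[(tert-butyldimethylsilyl)oxy]dec-9-en-1-yl]-2-pentyloxolan-3-ol
Conditions: AgOSO2CF3 (2 equiv), Ag2O (2 equiv), THF, dark, rt → 45 °C
Reagents that add atoms: none
Why: Silver-assisted intramolecular etherification, in which monovalent silver activates the C6 chloride and the C9 hydroxyl closes 5-exo-tet by SN2 with inversion (6R chloride to 6S ether), giving the 2,5-trans/2,3-cis oxolane; Ag2O takes up the acid so the TBS ether and alkene survive.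

**Step 10**
Reactants: 17 (2S,3S,5R)-5-[(1R)-1-[(tert-butyldimethylsilyl)oxy]dec-9-en-1-yl]-2-pentyloxolan-3-ol
Product: 19 tert-butyl{[(1R)-1-[(2R,4S,5S)-4-[(4-methoxybenzyl)oxy]-5-pentyloxolan-2-yl]dec-9-en-1-yl]oxy}dimethylsilane, via sodium alkoxide 18 (not isolated)
Conditions: NaH, THF/DMF, 0 °C; PMBCl, Bu4NI (cat.), 0 °C → rt
Reagents that add atoms: 4-methoxybenzyl chloride, COc1ccc(CCl)cc1
Why: Williamson etherification masks the ring hydroxyl with a group orthogonal to TBS; the trans-disposed distant silyl ether cannot migrate.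

**Step 11**
Reactants: 19 tert-butyl{[(1R)-1-[(2R,4S,5S)-4-[(4-methoxybenzyl)oxy]-5-pentyloxolan-2-yl]dec-9-en-1-yl]oxy}dimethylsilane
Product: 20 (1R)-1-[(2R,4S,5S)-4-[(4-methoxybenzyl)oxy]-5-pentyloxolan-2-yl]dec-9-en-1-ol
Conditions: Bu4NF, THF, rt → 40 °C
Reagents that add atoms: none
Why: Fluoride-driven desilylation frees only the C10 hydroxyl; the PMB ether, alkene and stereocenters are inert.

**Step 12**
Reactants: 20 (1R)-1-[(2R,4S,5S)-4-[(4-methoxybenzyl)oxy]-5-pentyloxolan-2-yl]dec-9-en-1-ol; 21 octadecanoyl chloride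
Product: 22 (1R)-1-[(2R,4S,5S)-4-[(4-methoxybenzyl)oxy]-5-pentyloxolan-2-yl]dec-9-en-1-yl octadecanoate
Conditions: Et3N, 4-(dimethylamino)pyridine (cat.), CH2Cl2, 0 °C → rt
Reagents that add atoms: none
Why: Nucleophilic-catalysed acylation of the single free secondary alcohol proceeds with retention at C10.

**Step 13**
Reactants: 22 (1R)-1-[(2R,4S,5S)-4-[(4-methoxybenzyl)oxy]-5-pentyloxolan-2-yl]dec-9-en-1-yl octadecanoate
Product: 23 (1R)-1-[(2R,4S,5S)-4-hydroxy-5-pentyloxolan-2-yl]dec-9-en-1-yl octadecanoate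
Conditions: DDQ, CH2Cl2/pH 7 phosphate buffer (10:1), 0 °C → rt
Reagents that add atoms: none
Why: Oxidative PMB ether cleavage (benzylic oxidation then hydrolysis) under neutral conditions leaves the ester, terminal alkene and all four stereocenters intact, and the trans 1,4-relationship makes acyl migration negligible.

**Compound list**
1 | (4R)-4-benzyl-1,3-oxazolidin-2-one | O=C1N[C@H](Cc2ccccc2)CO1 | starting material
2 | undec-10-enoyl chloride | C=CCCCCCCCCC(=O)Cl | starting material
3 | lithium (4R)-4-benzyl-2-oxo-1,3-oxazolidin-3-ide | O=C1N([Li])[C@H](Cc2ccccc2)CO1 | intermediate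
4 | (4R)-4-benzyl-3-(undec-10-enoyl)-1,3-oxazolidin-2-one | C=CCCCCCCCCC(=O)N1[C@H](Cc2ccccc2)COC1=O | intermediate
5 | sodium (1Z)-1-[(4R)-4-benzyl-2-oxo-1,3-oxazolidin-3-yl]undeca-1,10-dien-1-olate | C=CCCCCCCC/C=C(\O[Na])N1[C@H](Cc2ccccc2)COC1=O | intermediate
6 | (4R)-4-benzyl-3-[(2R)-2-hydroxyundec-10-enoyl]-1,3-oxazolidin-2-one | C=CCCCCCCC[C@@H](O)C(=O)N1[C@H](Cc2ccccc2)COC1=O | intermediate
7 | (2R)-2-hydroxy-N-methoxy-N-methylundec-10-enamide | C=CCCCCCCC[C@@H](O)C(=O)N(C)OC | intermediate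
8 | (2R)-2-[(tert-butyldimethylsilyl)oxy]-N-methoxy-N-methylundec-10-enamide | C=CCCCCCCC[C@@H](O[Si](C)(C)C(C)(C)C)C(=O)N(C)OC | intermediate
9 | bromomagnesium (3R)-3-[(tert-butyldimethylsilyl)oxy]-2-[methoxy(methyl)amino]dodec-11-en-2-olate | C=CCCCCCCC[C@@H](O[Si](C)(C)C(C)(C)C)C(C)(O[Mg]Br)N(C)OC | intermediate
10 | (3R)-3-[(tert-butyldimethylsilyl)oxy]dodec-11-en-2-one | C=CCCCCCCC[C@@H](O[Si](C)(C)C(C)(C)C)C(C)=O | intermediate
11 | heptanal | CCCCCCC=O | starting material
12 | (2R)-2-chloroheptanal | CCCCC[C@@H](Cl)C=O | intermediate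
13 | lithium (3R)-3-[(tert-butyldimethylsilyl)oxy]dodeca-1,11-dien-2-olate | C=CCCCCCCC[C@@H](O[Si](C)(C)C(C)(C)C)C(=C)O[Li] | intermediate
14 | (6R,7S,10R)-10-[(tert-butyldimethylsilyl)oxy]-6-chloro-7-hydroxynonadec-18-en-9-one | CCCCC[C@@H](Cl)[C@@H](O)CC(=O)[C@H](O[Si](C)(C)C(C)(C)C)CCCCCCCC=C | intermediate
15 | (6R,7S,10R)-10-[(tert-butyldimethylsilyl)oxy]-6-chloro-7-[(diethylboranyl)oxy]nonadec-18-en-9-one | CCCCC[C@@H](Cl)[C@@H](OB(CC)CC)CC(=O)[C@H](O[Si](C)(C)C(C)(C)C)CCCCCCCC=C | intermediate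
16 | (6R,7S,9R,10R)-10-[(tert-butyldimethylsilyl)oxy]-6-chlorononadec-18-ene-7,9-diol | CCCCC[C@@H](Cl)[C@@H](O)C[C@@H](O)[C@H](O[Si](C)(C)C(C)(C)C)CCCCCCCC=C | intermediate
17 | (2S,3S,5R)-5-[(1R)-1-[(tert-butyldimethylsilyl)oxy]dec-9-en-1-yl]-2-pentyloxolan-3-ol | C=CCCCCCCC[C@@H](O[Si](C)(C)C(C)(C)C)[C@H]1C[C@H](O)[C@H](CCCCC)O1 | intermediate
18 | sodium (2S,3S,5R)-5-[(1R)-1-[(tert-butyldimethylsilyl)oxy]dec-9-en-1-yl]-2-pentyloxolan-3-olate | C=CCCCCCCC[C@@H](O[Si](C)(C)C(C)(C)C)[C@H]1C[C@H](O[Na])[C@H](CCCCC)O1 | intermediate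
19 | tert-butyl{[(1R)-1-[(2R,4S,5S)-4-[(4-methoxybenzyl)oxy]-5-pentyloxolan-2-yl]dec-9-en-1-yl]oxy}dimethylsilane | C=CCCCCCCC[C@@H](O[Si](C)(C)C(C)(C)C)[C@H]1C[C@H](OCc2ccc(OC)cc2)[C@H](CCCCC)O1 | intermediate
20 | (1R)-1-[(2R,4S,5S)-4-[(4-methoxybenzyl)oxy]-5-pentyloxolan-2-yl]dec-9-en-1-ol | C=CCCCCCCC[C@@H](O)[C@H]1C[C@H](OCc2ccc(OC)cc2)[C@H](CCCCC)O1 | intermediate
21 | octadecanoyl chloride (stearoyl chloride) | CCCCCCCCCCCCCCCCCC(=O)Cl | starting material
22 | (1R)-1-[(2R,4S,5S)-4-[(4-methoxybenzyl)oxy]-5-pentyloxolan-2-yl]dec-9-en-1-yl octadecanoate | C=CCCCCCCC[C@@H](OC(=O)CCCCCCCCCCCCCCCCC)[C@H]1C[C@H](OCc2ccc(OC)cc2)[C@H](CCCCC)O1 | intermediate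
23 | (1R)-1-[(2R,4S,5S)-4-hydroxy-5-pentyloxolan-2-yl]dec-9-en-1-yl octadecanoate | C=CCCCCCCC[C@@H](OC(=O)CCCCCCCCCCCCCCCCC)[C@H]1C[C@H](O)[C@H](CCCCC)O1 | target

**Totals**
Total step count: 13. Longest linear sequence: 12 steps (steps 1–5, then 7–13); step 6 is a one-step side branch.

**Three steps most likely to fail**

Step 6 (enantiopurity, sense of induction and configurational stability of the α-chloroaldehyde). The fallback sets out from 11 and comes back at 12. Heptanal 11 is chlorinated as before, but the crude aldehyde is reduced at once with NaBH4 in MeOH at 0 °C to the configurationally stable (2R)-2-chloroheptan-1-ol F1. F1 can be chromatographed, stored, and its enantiomeric purity and absolute configuration checked (the enantiomeric catalyst is used if the sense is wrong). It is then oxidised with Dess–Martin periodinane (NaHCO3-buffered, CH2Cl2, 0 °C) to 12 immediately before the aldol. This replaces isolation of the labile aldehyde by a redox detour through a stable, analysable alcohol.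

Step 7 (diastereoselectivity of the aldol and base sensitivity of 12). The fallback sets out from 10 and comes back at 14. Ketone 10 is converted with LiN(iPr)2 and Me3SiCl (THF, −78 °C) into the silyl enol ether (3R)-3-[(tert-butyldimethylsilyl)oxy]-2-[(trimethylsilyl)oxy]dodeca-1,11-diene F2. F2 is added to 12 in a BF3·OEt2-promoted Mukaiyama aldol (CH2Cl2, −78 °C). The open transition state keeps the same anti-to-chlorine facial preference, no strongly basic enolate meets the chloroaldehyde, and aqueous work-up gives 14.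

Step 9 (silver-mediated ring closure in the presence of a free neighbouring hydroxyl). The fallback sets out from 14 and comes back at 19, bypassing steps 8–10. The C7 hydroxyl of 14 is first etherified with 4-methoxybenzyl 2,2,2-trichloroacetimidate and catalytic La(OSO2CF3)3 in toluene, giving (6R,7S,10R)-10-[(tert-butyldimethylsilyl)oxy]-6-chloro-7-[(4-methoxybenzyl)oxy]nonadec-18-en-9-one F3. The ketone is then reduced under Felkin–Anh control from the silyloxy center with LiBH(s-Bu)3 (THF, −78 °C) to (6R,7S,9R,10R)-10-[(tert-butyldimethylsilyl)oxy]-6-chloro-7-[(4-methoxybenzyl)oxy]nonadec-18-en-9-ol F4. With no free vicinal hydroxyl left, epoxide formation is impossible, and the C9 alkoxide (KN(SiMe3)2, THF, 0 °C → rt) closes the ring by a plain intramolecular Williamson SN2 with inversion at C6, delivering 19 directly.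

**Further compounds**
F1 | step 6 | (2R)-2-chloroheptan-1-ol | CCCCC[C@@H](Cl)CO
F2 | step 7 | (3R)-3-[(tert-butyldimethylsilyl)oxy]-2-[(trimethylsilyl)oxy]dodeca-1,11-diene | C=CCCCCCCC[C@@H](O[Si](C)(C)C(C)(C)C)C(=C)O[Si](C)(C)C
F3 | step 9 | (6R,7S,10R)-10-[(tert-butyldimethylsilyl)oxy]-6-chloro-7-[(4-methoxybenzyl)oxy]nonadec-18-en-9-one | CCCCC[C@@H](Cl)[C@@H](OCc1ccc(OC)cc1)CC(=O)[C@H](O[Si](C)(C)C(C)(C)C)CCCCCCCC=C
F4 | step 9 | (6R,7S,9R,10R)-10-[(tert-butyldimethylsilyl)oxy]-6-chloro-7-[(4-methoxybenzyl)oxy]nonadec-18-en-9-ol | CCCCC[C@@H](Cl)[C@@H](OCc1ccc(OC)cc1)C[C@@H](O)[C@H](O[Si](C)(C)C(C)(C)C)CCCCCCCC=C
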